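**Plan**

1. Labels: ring A is the quinolinone that carries the gem-dimethylpyran and ring B the second quinolinone (primed atoms). Ca is the ring-fusion CH next to CMe2, Cb the ring-fusion O–CH on C3 of ring A, and Cc the CH bearing the CH2C(CH3)2OH chain. O4 and O4' are the ether oxygens on rings A and B.
2. Cuts: first the Cb–H bond (back to a hemiketal) and the O–Si bond. Next C3'–Cc and O4'–Cb together, which opens the central pyran to 4-hydroxy-1-methylquinolin-2(1H)-one and a ring-A 3-alkylidene-4-pyranone. Last the exocyclic C=C (aldol) and the C3–acyl and O4–CMe2 bonds of that pyranone.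
3. Enabling feature: Cb and Cc stand 1,3 across Ca, so they are the carbonyl carbon and the β-carbon of an exocyclic enone on ring A, and the C3'/O4'–H pair of quinolinone B is the matching C,O-dinucleophile. The ring-A lactam C=O lies peri to the Cb ketone and offers the catalyst a two-point hydrogen-bond site.
4. Forward: the gem-dimethylpyranone is annulated onto ring A, the chain is joined by aldol condensation, the second quinolinone is added and the central pyran closed in one catalytic step, then hemiketal reduction and desilylation.
5. Stereochemistry: Cc comes from the chiral bifunctional catalyst. Ca follows by equilibration to the isomer with CMe2 and the chain trans. Cb is set by hydride addition to the oxocarbenium ion on the face of the H on Ca.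

Key step: step 6

Assumption: the sense of induction of the cinchona squaramide is assigned by analogy only; the quinine-derived catalyst is written, and should it favour the Si face of Cc, its quinidine-derived pseudoenantiomer is taken instead with nothing else changed.

Remark: hemiketal 15 is expected to stand in ring–chain equilibrium with its open form 14; either form enters step 7 through the same cation.

**Step 1**
Reactants: 1 4-hydroxy-1-methylquinolin-2(1H)-one; 2 3-methylbut-2-enoic acid
Product: 4 2,2,6-trimethyl-2,3-dihydro-4H-pyrano[3,2-c]quinoline-4,5(6H)-dione, via C-acylated quinolinone 3 (not isolated)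
Conditions: P2O5, MeSO3H, 70 °C
Reagents that add atoms: none
Why: Friedel–Crafts C-acylation of the enol carbon C3 of 1 by the activated acid, then 6-endo-trig oxa-Michael closure of the 4-OH onto the β,β-dimethyl enone, is the standard 2,2-dimethylchroman-4-one annulation of hydroxyarenes, and the anhydrous medium favours acylation over conjugate alkylation.

**Step 2**
Reactants: 5 3-methylbutane-1,3-diol
Product: 7 2-methyl-2,4-bis(triethylsilyloxy)butane, via primary mono-silyl ether 6 (not isolated)
Conditions: Et3SiOTf (2.5 equiv), 2,6-lutidine, CH2Cl2, −78 → 0 °C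
Reagents that add atoms: triethylsilyl trifluoromethanesulfonate, CC[Si](CC)(CC)OS(=O)(=O)C(F)(F)F
Why: A silyl triflate with 2,6-lutidine silylates the primary and also the hindered tertiary hydroxyl (standard silyl ether formation).

**Step 3**
Reactants: 7 2-methyl-2,4-bis(triethylsilyloxy)butane
Product: 9 3-methyl-3-(triethylsilyloxy)butanal, via alkoxysulfonium chloride 8 (not isolated)
Conditions: (COCl)2, DMSO, CH2Cl2, −78 → −40 °C; then Et3N, −78 → 0 °C
Reagents that add atoms: none
Why: Under Swern oxidation conditions a primary triethylsilyl ether is cleaved by the chlorosulfonium reagent and oxidised in the same pot, while the hindered tertiary silyl ether is left in place.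

**Step 4**
Reactants: 4 2,2,6-trimethyl-2,3-dihydro-4H-pyrano[3,2-c]quinoline-4,5(6H)-dione; 9 3-methyl-3-(triethylsilyloxy)butanal
Product: 11 3-[1-hydroxy-3-methyl-3-(triethylsilyloxy)butyl]-2,2,6-trimethyl-2,3-dihydro-4H-pyrano[3,2-c]quinoline-4,5(6H)-dione (diastereomer mixture), via lithium enolate 10 (not isolated)
Conditions: LiN(SiMe3)2, THF, −78 °C; then 9, −78 °C; AcOH quench at −78 °C
Reagents that add atoms: none
Why: The kinetic lithium enolate of the ring-A ketone (C3 is its only enolisable position) adds to the aldehyde in a directed aldol addition; the two new stereocentres are left uncontrolled because step 5 removes both, and the low temperature holds back β-loss of O4 from the enolate.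

**Step 5**
Reactants: 11 aldol adduct (diastereomer mixture)
Product: 13 (Z)-2,2,6-trimethyl-3-[3-methyl-3-(triethylsilyloxy)butylidene]-2,3-dihydro-4H-pyrano[3,2-c]quinoline-4,5(6H)-dione, via methanesulfonate 12 (not isolated)
Conditions: MsCl, Et3N, CH2Cl2, 0 °C; then DBU, 0 → 25 °C
Reagents that add atoms: none
Why: Mesylation and E1cB elimination through the ketone enolate complete the aldol condensation, and the Z isomer (chain syn to the ketone) is expected because the E isomer would press the chain against the gem-dimethyl group (allylic 1,3-strain).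

**Step 6**
Reactants: 13 (Z)-alkylidene pyranoquinolinedione; 1 4-hydroxy-1-methylquinolin-2(1H)-one
Product: 15 pentacyclic hemiketal (Ca S; Cb S with OH cis to the H on Ca; Cc R; chain on Cc trans to CMe2 and kept as triethylsilyl ether), via open Michael adduct 14 (not isolated)
Conditions: 3-{[3,5-bis(trifluoromethyl)phenyl]amino}-4-{[(8α,9S)-6'-methoxycinchonan-9-yl]amino}cyclobut-3-ene-1,2-dione (10 mol %), CH2Cl2, 25 °C
Reagents that add atoms: none
Why: The quinuclidine nitrogen of the catalyst takes the 4-OH proton of 1 while the squaramide N–H pair binds the peri ketone/lactam carbonyl pair of 13, C3' adds to the Re face of the exocyclic β-carbon Cc of the s-cis-locked enone, the ring-A enolate is protonated at Ca, and O4'–H then adds to the Cb ketone. The closest known reaction type is the organocatalytic Michael addition–hemiketalisation of 4-hydroxycoumarins and 4-hydroxyquinolin-2-ones with enones (warfarin-type adducts). The central pyran closes by 6-exo-trig attack of the enol oxygen O4' on the ketone carbon Cb. Cc (R) is set by the catalyst; Ca is set by protonation and is expected to be corrected, through enolisation of the open form 14 under the amine, to the isomer with CMe2 and the chain trans (trans-diaxial on the new ring, the chain held pseudo-axial by the C2'=O lactam carbonyl); the hemiketal carbon settles cis-fused with axial OH under ring–chain equilibrium and is erased in step 7. The step needs C- over O-alkylation and 1,4- over 1,2-addition, which the soft enol carbon C3' and the reversibility of O-addition secure, and it needs a single enone geometry and face, which the Z-configured, conformationally locked exocyclic enone with its two-point binding site provides.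

**Step 7**
Reactants: 15 pentacyclic hemiketal
Product: 17 triethylsilyl ether of the target (Ca R; Cb S; Cc R; H on Ca and H on Cb cis), via oxocarbenium ion 16 (not isolated)
Conditions: Et3SiH, BF3·OEt2, CH2Cl2, −78 → −20 °C
Reagents that add atoms: none
Why: Ionic hydrogenation of a cyclic hemiketal: BF3 ionises 15 to the O4'- and O4-stabilised cation 16, whose two envelope flaps (CMe2 and Cc) must lie on the face opposite the H on Ca and whose pseudo-axial CMe2 methyl blocks that face, so Et3SiH should deliver hydride to Cb on the convex face, cis to the H on Ca, while exchange of that H through the enol ether at the cation stage lets any residual Ca epimer converge.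

**Step 8**
Reactants: 17 triethylsilyl ether of the target
Product: 18 CNP0202276.1 (Ca R; Cb S; Cc R)
Conditions: Bu4NF, THF, 0 → 25 °C
Reagents that add atoms: none
Why: Fluoride cleaves the Si–O bond of the tertiary silyl ether (standard desilylation) and touches no stereocentre.

**Compound list**

1 | 4-hydroxy-1-methylquinolin-2(1H)-one | Cn1c(=O)cc(O)c2ccccc21 | starting material
2 | 3-methylbut-2-enoic acid | CC(C)=CC(=O)O | starting material
3 | 4-hydroxy-1-methyl-3-(3-methylbut-2-enoyl)quinolin-2(1H)-one | Cn1c(=O)c(C(=O)C=C(C)C)c(O)c2ccccc21 | intermediate (not isolated)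
4 | 2,2,6-trimethyl-2,3-dihydro-4H-pyrano[3,2-c]quinoline-4,5(6H)-dione | Cn1c(=O)c2c(c3ccccc31)OC(C)(C)CC2=O | intermediate
5 | 3-methylbutane-1,3-diol | CC(C)(O)CCO | starting material
6 | 2-methyl-4-(triethylsilyloxy)butan-2-ol | CC[Si](CC)(CC)OCCC(C)(C)O | intermediate (not isolated)
7 | 2-methyl-2,4-bis(triethylsilyloxy)butane | CC[Si](CC)(CC)OCCC(C)(C)O[Si](CC)(CC)CC | intermediate
8 | dimethyl[3-methyl-3-(triethylsilyloxy)butoxy]sulfonium chloride | C[S+](C)OCCC(C)(C)O[Si](CC)(CC)CC.[Cl-] | intermediate (not isolated)
9 | 3-methyl-3-(triethylsilyloxy)butanal | CC[Si](CC)(CC)OC(C)(C)CC=O | intermediate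
10 | lithium 2,2,6-trimethyl-5-oxo-5,6-dihydro-2H-pyrano[3,2-c]quinolin-4-olate (lithium enolate of 4) | Cn1c(=O)c2c(c3ccccc31)OC(C)(C)C=C2[O-].[Li+] | intermediate (not isolated)
11 | 3-[1-hydroxy-3-methyl-3-(triethylsilyloxy)butyl]-2,2,6-trimethyl-2,3-dihydro-4H-pyrano[3,2-c]quinoline-4,5(6H)-dione, diastereomer mixture | Cn1c(=O)c2c(c3ccccc31)OC(C)(C)C(C(O)CC(C)(C)O[Si](CC)(CC)CC)C2=O | intermediate
12 | methanesulfonate of 11 | Cn1c(=O)c2c(c3ccccc31)OC(C)(C)C(C(OS(C)(=O)=O)CC(C)(C)O[Si](CC)(CC)CC)C2=O | intermediate (not isolated)
13 | (Z)-2,2,6-trimethyl-3-[3-methyl-3-(triethylsilyloxy)butylidene]-2,3-dihydro-4H-pyrano[3,2-c]quinoline-4,5(6H)-dione | Cn1c(=O)c2c(c3ccccc31)OC(C)(C)/C(=C/CC(C)(C)O[Si](CC)(CC)CC)C2=O | intermediate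
14 | (3S)-3-[(1R)-1-(4-hydroxy-1-methyl-2-oxo-1,2-dihydroquinolin-3-yl)-3-methyl-3-(triethylsilyloxy)butyl]-2,2,6-trimethyl-2,3-dihydro-4H-pyrano[3,2-c]quinoline-4,5(6H)-dione (open Michael adduct) | Cn1c(=O)c2c(c3ccccc31)OC(C)(C)[C@H]([C@@H](CC(C)(C)O[Si](CC)(CC)CC)c1c(O)c3ccccc3n(C)c1=O)C2=O | intermediate (not isolated)
15 | pentacyclic hemiketal: rings A and B joined through the new pyran, OH on Cb cis to the H on Ca, chain CH2C(CH3)2OSiEt3 on Cc trans to CMe2 (Ca S, Cb S, Cc R) | Cn1c(=O)c2c(c3ccccc31)OC(C)(C)[C@H]1[C@]2(O)Oc2c(c(=O)n(C)c3ccccc23)[C@@H]1CC(C)(C)O[Si](CC)(CC)CC | intermediate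
16 | oxocarbenium ion from 15 (Cb=O4' cation, hydroxytrifluoroborate counter-ion; Ca S, Cc R) | Cn1c(=O)c2c(c3ccccc31)OC(C)(C)[C@H]1C2=[O+]c2c(c(=O)n(C)c3ccccc23)[C@@H]1CC(C)(C)O[Si](CC)(CC)CC.O[B-](F)(F)F | intermediate (not isolated)
17 | triethylsilyl ether of the target: H on Ca, H on Cb and the chain on Cc all on one face (Ca R, Cb S, Cc R) | Cn1c(=O)c2c(c3ccccc31)OC(C)(C)[C@H]1[C@@H]2Oc2c(c(=O)n(C)c3ccccc23)[C@@H]1CC(C)(C)O[Si](CC)(CC)CC | intermediate
18 | CNP0202276.1: cis-fused bis-pyrano bis-quinolinone with CH2C(CH3)2OH on Cc (Ca R, Cb S, Cc R) | Cn1c(=O)c2c(c3ccccc31)OC(C)(C)[C@H]1[C@@H]2Oc2c(c(=O)n(C)c3ccccc23)[C@@H]1CC(C)(C)O | target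

**Count and risks**

Total steps: 8. Longest linear sequence: 7 steps (5 → 7 → 9 → 11 → 13 → 15 → 17 → 18).

Step 6. The conjugate addition to the hindered, electron-rich exocyclic enone may be slow or poorly face-selective under hydrogen-bond catalysis, the protonation at Ca may give the cis isomer that is slow to equilibrate, and long exposure to base may erode the configuration at Cc by retro-addition. Fallback, setting out from 13: the nucleophile is used as its silyl enol ether, 1-methyl-4-(trimethylsilyloxy)quinolin-2(1H)-one F1 (from 1 with Me3SiCl and Et3N), in a Mukaiyama–Michael addition under a chiral Lewis acid, Cu(OTf)2 with (S,S)-2,2'-(propane-2,2-diyl)bis(4-tert-butyl-4,5-dihydrooxazole) and (CF3)2CHOH in CH2Cl2 at −20 °C. The divalent copper centre is chelated by the peri ketone/lactam carbonyl pair of 13, the fluorinated alcohol takes up the silyl group, and the released adduct 14 closes to 15, where the route is rejoined.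

Step 7. Hydride may be delivered to the other face of the cation and give the trans ring fusion, the side-chain oxygen may take part at the cationic carbon, the product ether may ionise again at Cb–O4' and be reduced further, or the tertiary silyl ether may ionise. Fallback, setting out from 15: acid-catalysed dehydration (pyridinium p-toluenesulfonate, toluene, 4 Å sieves, 60 °C) should give the pentacyclic Ca=Cb enol ether F2, and Bu4NF then frees its tertiary alcohol F3. Hydrogenation of F3 with [Ir(cod)(PCy3)(py)]PF6 (H2, CH2Cl2), the cationic iridium being held by the hydroxyl, should add both hydrogens to the face of the side chain, which sets Ca and Cb together and arrives directly at 18.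

Step 4. The lithium enolate may open ring A by β-elimination of O4 (retro-oxa-Michael), or the aldolate may revert before the quench. Fallback, setting out from 4: soft enolisation (Me3SiOTf, Et3N, CH2Cl2, 0 °C) gives the silyl dienol ether 2,2,6-trimethyl-4-(trimethylsilyloxy)-2H-pyrano[3,2-c]quinolin-5(6H)-one F4, which is combined with 9 in a Mukaiyama aldol addition (BF3·OEt2, CH2Cl2, −78 °C) without any free enolate and returns to the route at 11.

**Further compounds**

F1 | step 6 | 1-methyl-4-(trimethylsilyloxy)quinolin-2(1H)-one | Cn1c(=O)cc(O[Si](C)(C)C)c2ccccc21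
F2 | step 7 | pentacyclic Ca=Cb enol ether, chain as triethylsilyl ether (Cc R) | Cn1c(=O)c2c(c3ccccc31)OC(C)(C)C1=C2Oc2c(c(=O)n(C)c3ccccc23)[C@@H]1CC(C)(C)O[Si](CC)(CC)CC
F3 | step 7 | pentacyclic Ca=Cb enol ether with free tertiary alcohol (Cc R) | Cn1c(=O)c2c(c3ccccc31)OC(C)(C)C1=C2Oc2c(c(=O)n(C)c3ccccc23)[C@@H]1CC(C)(C)O
F4 | step 4 | 2,2,6-trimethyl-4-(trimethylsilyloxy)-2H-pyrano[3,2-c]quinolin-5(6H)-one | Cn1c(=O)c2c(c3ccccc31)OC(C)(C)C=C2O[Si](C)(C)C
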